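**Retrosynthetic overview**
- The target comes from fluoride desilylation of its bis-TES ester, made by esterifying the C6 hydroxyl of the macrocyclic hydroxy acetate with a protected (R)-2,3-dihydroxy-2-methylpropanoic acid (from methallyl alcohol by Sharpless epoxidation).
- The ten-membered ring and the C6/C7 stereocentres come from an intramolecular CrCl2 (Nozaki–Hiyama) allylation of an enal by a 3-(bromomethyl)butenolide (C6–C7 bond), with C8 already set.
- The open precursor comes from a late Negishi sp3–sp2 coupling (C1–C2 bond) of a C2–C6/C15 alkylzinc with a C1/C7–C14 vinyl iodide butenolide.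
- The alkyl iodide comes from but-2-yne-1,4-diol (hydroalumination/iodination fixes C4=C5); the vinyl iodide comes from (S)-epichlorohydrin and ethynyltrimethylsilane (C8), with carboalumination fixing C1=C10.
- Ring order: butenolide first (ring-closing metathesis), then the ten-membered carbocycle (allylation); the butenolide becomes the α-methylene-γ-lactone in that step.

Assumption: positions are named by germacrane numbering (lactone C12–O–C8, ester oxygen on C6, C15 = acetoxymethyl carbon on C4, C14 = methyl on C10), and the six building blocks are taken as commercial. TBDPS = tert-butyldiphenylsilyl, TBS = tert-butyldimethylsilyl, TES = triethylsilyl.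

**Alkyl iodide fragment (C2–C6, C15)**

Step 1
Reactants: 1 but-2-yne-1,4-diol
Product: 2 4-[(tert-butyldiphenylsilyl)oxy]but-2-yn-1-ol
Conditions: NaH (1.0 equiv), THF, 0 °C; TBDPSCl (1.0 equiv), rt
Reagents that add atoms: tert-butyl(chloro)diphenylsilane, CC(C)(C)[Si](Cl)(c1ccccc1)c1ccccc1
Why: Monosilylation of the symmetric diol through its sparingly soluble monosodium alkoxide (Williamson-type O-silylation) differentiates the future C6 and C15 oxygens.

Step 2
Reactants: 2 4-[(tert-butyldiphenylsilyl)oxy]but-2-yn-1-ol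
Product: 4 (2Z)-4-[(tert-butyldiphenylsilyl)oxy]-3-iodobut-2-en-1-ol, via cyclic sodium vinylalanate 3 (not isolated)
Conditions: NaAlH2(OCH2CH2OMe)2 (Red-Al), THF, 0 °C → rt; then I2, −78 → 0 °C
Reagents that add atoms: iodine, [I][I]
Why: Hydroxyl-directed trans-hydroalumination of the propargylic alcohol places aluminium on the distal alkyne carbon cis to the CH2O group, and iodinolysis with retention gives the Z-iodide that fixes the C4=C5 geometry.

Step 3
Reactants: 4 (2Z)-4-[(tert-butyldiphenylsilyl)oxy]-3-iodobut-2-en-1-ol; 5 potassium trifluoro(vinyl)borate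
Product: 6 (2E)-3-{[(tert-butyldiphenylsilyl)oxy]methyl}penta-2,4-dien-1-ol
Conditions: PdCl2(dppf) (5 mol%), Cs2CO3, THF/H2O (9:1), 65 °C
Reagents that add atoms: none
Why: Suzuki–Miyaura coupling of the vinyl iodide proceeds with retention, so the new vinyl group (C3–C2) sits cis to C6 as the ring requires.

Step 4
Reactants: 6 (2E)-3-{[(tert-butyldiphenylsilyl)oxy]methyl}penta-2,4-dien-1-ol
Product: 7 (2E)-3-{[(tert-butyldiphenylsilyl)oxy]methyl}penta-2,4-dienal
Conditions: MnO2, CH2Cl2, rt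
Reagents that add atoms: none
Why: MnO2 oxidises only the allylic alcohol (allylic oxidation) and leaves the silyl ether and olefin geometry alone.

Step 5
Reactants: 7 (2E)-3-{[(tert-butyldiphenylsilyl)oxy]methyl}penta-2,4-dienal
Product: 8 tert-butyl{[(2E)-2-ethenyl-4,4-dimethoxybut-2-en-1-yl]oxy}diphenylsilane
Conditions: HC(OMe)3, PPTS (cat.), MeOH, 0 °C → rt
Reagents that add atoms: trimethyl orthoformate, COC(OC)OC; methanol, CO
Why: Acid-catalysed acetalisation masks the C6 aldehyde for the organometallic steps that follow.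

Step 6
Reactants: 8 tert-butyl{[(2E)-2-ethenyl-4,4-dimethoxybut-2-en-1-yl]oxy}diphenylsilane
Product: 10 (3E)-5,5-dimethoxy-3-{[(tert-butyldiphenylsilyl)oxy]methyl}pent-3-en-1-ol, via B-alkyl-9-BBN adduct 9 (not isolated)
Conditions: 9-BBN (1.2 equiv), THF, 0 °C → rt; then NaOH (3 M), H2O2 (30%), 0 °C
Reagents that add atoms: hydrogen peroxide, OO
Why: Anti-Markovnikov hydroboration with bulky 9-BBN takes only the terminal vinyl group (the trisubstituted alkene flanked by two allylic oxygens is hindered and deactivated), and oxidation gives the primary alcohol at C2.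

Step 7
Reactants: 10 (3E)-5,5-dimethoxy-3-{[(tert-butyldiphenylsilyl)oxy]methyl}pent-3-en-1-ol
Product: 11 tert-butyl{[(2E)-2-(2-iodoethyl)-4,4-dimethoxybut-2-en-1-yl]oxy}diphenylsilane
Conditions: PPh3, imidazole, I2, CH2Cl2, 0 °C
Reagents that add atoms: iodine, [I][I]
Why: Appel-type iodination of the primary alcohol under imidazole-buffered conditions that spare the acetal.

**Vinyl iodide butenolide fragment (C1, C7–C14)**

Step 8
Reactants: 12 ethynyltrimethylsilane; 13 (S)-epichlorohydrin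
Product: 15 (2S)-1-chloro-5-(trimethylsilyl)pent-4-yn-2-ol, via lithium (trimethylsilyl)acetylide 14 (not isolated)
Conditions: n-BuLi, THF, −78 °C; BF3·OEt2; then 13, −78 °C
Reagents that add atoms: none
Why: Yamaguchi–Hirao epoxide opening by the acetylide/BF3 at the unsubstituted epoxide carbon leaves the stereocentre (future C8) untouched.

Step 9
Reactants: 15 (2S)-1-chloro-5-(trimethylsilyl)pent-4-yn-2-ol
Product: 17 (3S)-6-(trimethylsilyl)hex-1-en-5-yn-3-ol, via epoxide 16 (not isolated)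
Conditions: Me3S+ I− (4 equiv), n-BuLi (3.9 equiv), THF, −10 °C → rt
Reagents that add atoms: trimethylsulfonium iodide, C[S+](C)C.[I-]
Why: The ylide first closes the chlorohydrin to the terminal epoxide, then opens it at CH2 and loses Me2S (one-carbon homologation of an epoxide to an allylic alcohol), with the C–O stereocentre retained.

Step 10
Reactants: 17 (3S)-6-(trimethylsilyl)hex-1-en-5-yn-3-ol
Product: 18 (3S)-hex-1-en-5-yn-3-ol
Conditions: K2CO3 (cat.), MeOH, rt
Reagents that add atoms: none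
Why: Mild methanolysis of the alkynyl C–Si bond frees the terminal alkyne.

Step 11
Reactants: 18 (3S)-hex-1-en-5-yn-3-ol
Product: 20 (3S,5E)-6-iodo-5-methylhexa-1,5-dien-3-ol, via vinylalane 19 (not isolated)
Conditions: AlMe3 (3.5 equiv), Cp2ZrCl2 (0.3 equiv), CH2Cl2, 0 °C → rt; then I2, THF, −30 °C
Reagents that add atoms: trimethylaluminium, C[Al](C)C; iodine, [I][I]
Why: Negishi zirconium-catalysed methylalumination adds Me and Al syn across the terminal alkyne (Me to the internal carbon), and iodinolysis with retention gives the E-vinyl iodide, which installs C14 and fixes the C1=C10 geometry.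

Step 12
Reactants: 21 methyl 2-(hydroxymethyl)prop-2-enoate
Product: 22 methyl 2-{[(tert-butyldimethylsilyl)oxy]methyl}prop-2-enoate
Conditions: TBSCl, imidazole, CH2Cl2, 0 °C → rt
Reagents that add atoms: tert-butyl(chloro)dimethylsilane, CC(C)(C)[Si](C)(C)Cl
Why: Standard silylation of the primary allylic alcohol protects the future C13 oxygen.

Step 13
Reactants: 22 methyl 2-{[(tert-butyldimethylsilyl)oxy]methyl}prop-2-enoate
Product: 23 2-{[(tert-butyldimethylsilyl)oxy]methyl}prop-2-enoic acid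
Conditions: LiOH, THF/H2O, 0 °C; then HCl (1 M) to pH 4
Reagents that add atoms: lithium hydroxide, [Li+].[OH-]
Why: Low-temperature saponification of the methyl ester leaves the primary silyl ether in place.

Step 14
Reactants: 20 (3S,5E)-6-iodo-5-methylhexa-1,5-dien-3-ol; 23 2-{[(tert-butyldimethylsilyl)oxy]methyl}prop-2-enoic acid
Product: 24 (3S,5E)-6-iodo-5-methylhexa-1,5-dien-3-yl 2-{[(tert-butyldimethylsilyl)oxy]methyl}prop-2-enoate
Conditions: dicyclohexylcarbodiimide, DMAP (cat.), CH2Cl2, 0 °C → rt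
Reagents that add atoms: none
Why: Steglich esterification acylates the secondary allylic alcohol without involving the stereocentre.

Step 15
Reactants: 24 (3S,5E)-6-iodo-5-methylhexa-1,5-dien-3-yl 2-{[(tert-butyldimethylsilyl)oxy]methyl}prop-2-enoate
Product: 25 (5S)-3-{[(tert-butyldimethylsilyl)oxy]methyl}-5-[(2E)-3-iodo-2-methylprop-2-en-1-yl]furan-2(5H)-one
Conditions: RuCl2(=CHPh)(PCy3)(H2IMes) (second-generation Grubbs catalyst, 5 mol%), CH2Cl2, 40 °C
Reagents that add atoms: none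
Why: Ring-closing metathesis between the vinyl group and the acrylate closes the five-membered butenolide with loss of ethene, and the trisubstituted vinyl iodide is inert to the catalyst.

**Fragment union and endgame**

Step 16
Reactants: 11 tert-butyl{[(2E)-2-(2-iodoethyl)-4,4-dimethoxybut-2-en-1-yl]oxy}diphenylsilane; 25 (5S)-3-{[(tert-butyldimethylsilyl)oxy]methyl}-5-[(2E)-3-iodo-2-methylprop-2-en-1-yl]furan-2(5H)-one
Product: 27 (5S)-3-{[(tert-butyldimethylsilyl)oxy]methyl}-5-[(2E,6E)-8,8-dimethoxy-2-methyl-6-{[(tert-butyldiphenylsilyl)oxy]methyl}octa-2,6-dien-1-yl]furan-2(5H)-one, via alkylzinc iodide 26 (not isolated)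
Conditions: Zn dust, LiCl, THF, 40 °C; then 25, PdCl2(dppf) (5 mol%), THF/NMP, rt → 45 °C
Reagents that add atoms: none
Why: Zinc insertion into the primary iodide and a palladium-catalysed Negishi sp3–sp2 coupling (retention at the vinyl iodide) join C2 to C1 under neutral conditions that the butenolide, acetal and silyl ethers tolerate.

Step 17
Reactants: 27 the coupled bis-silyl acetal
Product: 28 (2E,6E)-8-[(2S)-4-(hydroxymethyl)-5-oxo-2,5-dihydrofuran-2-yl]-7-methyl-3-{[(tert-butyldiphenylsilyl)oxy]methyl}octa-2,6-dienal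
Conditions: AcOH/THF/H2O (3:1:1), 35 °C
Reagents that add atoms: water, O
Why: Aqueous acid hydrolyses the dimethyl acetal and the primary TBS ether in one operation while the far more robust TBDPS ether survives.

Step 18
Reactants: 28 the hydroxy enal
Product: 30 (2E,6E)-8-[(2S)-4-(bromomethyl)-5-oxo-2,5-dihydrofuran-2-yl]-7-methyl-3-{[(tert-butyldiphenylsilyl)oxy]methyl}octa-2,6-dienal, via mesylate 29 (not isolated)
Conditions: MsCl, Et3N, CH2Cl2, −30 °C; then LiBr, THF, 0 °C
Reagents that add atoms: lithium bromide, [Li+].[Br-]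
Why: Mesylation followed by SN2 displacement with bromide converts the primary allylic alcohol to the allylic bromide without touching the enal.

Step 19
Reactants: 30 the bromo enal
Product: 31 (6R,7S,8S)-15-[(tert-butyldiphenylsilyl)oxy]-6-hydroxygermacra-1(10)E,4E,11(13)-trien-12,8-olide (C3 and C6 cis on C4=C5, trans-fused lactone)
Conditions: CrCl2 (8 equiv), THF, rt, 30 added by syringe pump over 10 h (final 0.002 M)
Reagents that add atoms: none
Why: Intramolecular Nozaki–Hiyama allylation closes the ten-membered ring at C6–C7; the ring-locked E-allylchromium reacts at its γ-carbon through a chair Zimmerman–Traxler transition state (6,7-anti) on the butenolide face opposite the C8 side chain (7,8-trans), which sets C6 and C7 and unveils the α-methylene lactone.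

Step 20
Reactants: 31 the macrocyclic silyl ether
Product: 32 (6R,7S,8S)-6,15-dihydroxygermacra-1(10)E,4E,11(13)-trien-12,8-olide
Conditions: HF·pyridine, pyridine, THF, 0 °C → rt
Reagents that add atoms: none
Why: Buffered fluoride cleaves the primary TBDPS ether without base that could add to or translactonise the α-methylene lactone.

Step 21
Reactants: 32 the diol
Product: 33 (6R,7S,8S)-15-acetoxy-6-hydroxygermacra-1(10)E,4E,11(13)-trien-12,8-olide
Conditions: AcCl (1.1 equiv), 2,4,6-collidine, CH2Cl2, −78 °C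
Reagents that add atoms: acetyl chloride, CC(=O)Cl
Why: Kinetically selective acetylation takes the unhindered primary allylic alcohol over the secondary C6 hydroxyl, which is flanked by the ring fusion.

**Side-chain acid**

Step 22
Reactants: 34 2-methylprop-2-en-1-ol
Product: 35 [(2S)-2-methyloxiran-2-yl]methanol
Conditions: Ti(OiPr)4 (5 mol%), L-(+)-diethyl tartrate (6 mol%), t-BuOOH, 4 Å MS, CH2Cl2, −20 °C
Reagents that add atoms: tert-butyl hydroperoxide, CC(C)(C)OO
Why: Sharpless asymmetric epoxidation with L-(+)-tartrate delivers oxygen to the face that gives the S epoxy alcohol (about 90–95% ee; the minor enantiomer ends up as a separable diastereomer after step 26).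

Step 23
Reactants: 35 [(2S)-2-methyloxiran-2-yl]methanol
Product: 36 (2R)-2-methyloxirane-2-carboxylic acid
Conditions: RuCl3·H2O (2 mol%), NaIO4, MeCN/CCl4/H2O, rt
Reagents that add atoms: water, O
Why: Catalytic ruthenium tetroxide oxidation takes the primary alcohol to the acid and leaves the epoxide and the quaternary stereocentre untouched (the descriptor changes only through priorities).

Step 24
Reactants: 36 (2R)-2-methyloxirane-2-carboxylic acid
Product: 37 (2R)-2,3-dihydroxy-2-methylpropanoic acid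
Conditions: NaOH (2 M, aq), 70 °C; then HCl to pH 2
Reagents that add atoms: sodium hydroxide, [Na+].[OH-]
Why: Hydroxide opens the epoxide by SN2 at the unhindered CH2, so the C–O bond at the quaternary carbon is kept and the configuration is retained.

Step 25
Reactants: 37 (2R)-2,3-dihydroxy-2-methylpropanoic acid
Product: 39 (2R)-2-methyl-2,3-bis[(triethylsilyl)oxy]propanoic acid, via tris-silyl compound 38 (not isolated)
Conditions: Et3SiOTf (3.5 equiv), 2,6-lutidine, CH2Cl2, −78 → 0 °C; then MeOH, K2CO3 (cat.), 0 °C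
Reagents that add atoms: triethylsilyl trifluoromethanesulfonate, CC[Si](CC)(CC)OS(=O)(=O)C(F)(F)F
Why: Exhaustive silylation followed by selective methanolysis of the labile silyl ester gives the acid with both hydroxyls masked as fluoride-labile ethers.

**Completion**

Step 26
Reactants: 33 (6R,7S,8S)-15-acetoxy-6-hydroxygermacra-1(10)E,4E,11(13)-trien-12,8-olide; 39 (2R)-2-methyl-2,3-bis[(triethylsilyl)oxy]propanoic acid
Product: 41 (6R,7R,8S)-15-acetoxy-6-{[(2R)-2-methyl-2,3-bis(triethylsilyloxy)propanoyl]oxy}germacra-1(10)E,4E,11(13)-trien-12,8-olide, via mixed anhydride 40 (not isolated)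
Conditions: 2,4,6-Cl3C6H2COCl, Et3N, toluene, rt; then 33, DMAP, toluene, rt → 40 °C
Reagents that add atoms: none
Why: Yamaguchi esterification through the trichlorobenzoyl anhydride acylates the hindered secondary C6 hydroxyl with retention at C6 and at the quaternary centre of the acid.

Step 27
Reactants: 41 the bis-TES ester
Product: 42 the target, (6R,7R,8S)-15-acetoxy-6-{[(2R)-2,3-dihydroxy-2-methylpropanoyl]oxy}germacra-1(10)E,4E,11(13)-trien-12,8-olide
Conditions: HF·pyridine, pyridine, THF, 0 °C → rt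
Reagents that add atoms: none
Why: Buffered fluoride desilylation removes both TES ethers under conditions mild enough for the acetate, the allylic ester, the α-methylene lactone and the acid-sensitive cyclodecadiene.

**Compound list**

1 | but-2-yne-1,4-diol | OCC#CCO | starting material
2 | 4-[(tert-butyldiphenylsilyl)oxy]but-2-yn-1-ol | OCC#CCO[Si](c1ccccc1)(c1ccccc1)C(C)(C)C | intermediate
3 | cyclic sodium vinylalanate (ring O–CH2–CH=C(CH2OTBDPS)–Al(OCH2CH2OMe)2) | [Na+].COCCO[Al-]1(OCCOC)OCC=C1CO[Si](c1ccccc1)(c1ccccc1)C(C)(C)C | intermediate (not isolated)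
4 | (2Z)-4-[(tert-butyldiphenylsilyl)oxy]-3-iodobut-2-en-1-ol | OC/C=C(\I)CO[Si](c1ccccc1)(c1ccccc1)C(C)(C)C | intermediate
5 | potassium trifluoro(vinyl)borate | [K+].C=C[B-](F)(F)F | starting material
6 | (2E)-3-{[(tert-butyldiphenylsilyl)oxy]methyl}penta-2,4-dien-1-ol | OC/C=C(\C=C)CO[Si](c1ccccc1)(c1ccccc1)C(C)(C)C | intermediate
7 | (2E)-3-{[(tert-butyldiphenylsilyl)oxy]methyl}penta-2,4-dienal | O=C/C=C(\C=C)CO[Si](c1ccccc1)(c1ccccc1)C(C)(C)C | intermediate
8 | tert-butyl{[(2E)-2-ethenyl-4,4-dimethoxybut-2-en-1-yl]oxy}diphenylsilane | COC(OC)/C=C(\C=C)CO[Si](c1ccccc1)(c1ccccc1)C(C)(C)C | intermediate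
9 | 9-[(3E)-5,5-dimethoxy-3-{[(tert-butyldiphenylsilyl)oxy]methyl}pent-3-en-1-yl]-9-borabicyclo[3.3.1]nonane | COC(OC)/C=C(\CCB1C2CCCC1CCC2)CO[Si](c1ccccc1)(c1ccccc1)C(C)(C)C | intermediate (not isolated)
10 | (3E)-5,5-dimethoxy-3-{[(tert-butyldiphenylsilyl)oxy]methyl}pent-3-en-1-ol | COC(OC)/C=C(\CCO)CO[Si](c1ccccc1)(c1ccccc1)C(C)(C)C | intermediate
11 | tert-butyl{[(2E)-2-(2-iodoethyl)-4,4-dimethoxybut-2-en-1-yl]oxy}diphenylsilane | COC(OC)/C=C(\CCI)CO[Si](c1ccccc1)(c1ccccc1)C(C)(C)C | intermediate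
12 | ethynyltrimethylsilane | C#C[Si](C)(C)C | starting material
13 | (S)-epichlorohydrin, (2S)-2-(chloromethyl)oxirane | ClC[C@@H]1CO1 | starting material
14 | lithium (trimethylsilyl)acetylide | [Li+].[C-]#C[Si](C)(C)C | intermediate (not isolated)
15 | (2S)-1-chloro-5-(trimethylsilyl)pent-4-yn-2-ol | O[C@H](CCl)CC#C[Si](C)(C)C | intermediate
16 | trimethyl{3-[(2S)-oxiran-2-yl]prop-1-yn-1-yl}silane | C[Si](C)(C)C#CC[C@H]1CO1 | intermediate (not isolated)
17 | (3S)-6-(trimethylsilyl)hex-1-en-5-yn-3-ol | C=C[C@@H](O)CC#C[Si](C)(C)C | intermediate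
18 | (3S)-hex-1-en-5-yn-3-ol | C=C[C@@H](O)CC#C | intermediate
19 | dimethylaluminium (3S,5E)-6-(dimethylalumanyl)-5-methylhexa-1,5-dien-3-olate | C=C[C@@H](O[Al](C)C)C/C(C)=C/[Al](C)C | intermediate (not isolated)
20 | (3S,5E)-6-iodo-5-methylhexa-1,5-dien-3-ol | C=C[C@@H](O)C/C(C)=C/I | intermediate
21 | methyl 2-(hydroxymethyl)prop-2-enoate | C=C(CO)C(=O)OC | starting material
22 | methyl 2-{[(tert-butyldimethylsilyl)oxy]methyl}prop-2-enoate | C=C(CO[Si](C)(C)C(C)(C)C)C(=O)OC | intermediate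
23 | 2-{[(tert-butyldimethylsilyl)oxy]methyl}prop-2-enoic acid | C=C(CO[Si](C)(C)C(C)(C)C)C(=O)O | intermediate
24 | (3S,5E)-6-iodo-5-methylhexa-1,5-dien-3-yl 2-{[(tert-butyldimethylsilyl)oxy]methyl}prop-2-enoate | C=C[C@@H](OC(=O)C(=C)CO[Si](C)(C)C(C)(C)C)C/C(C)=C/I | intermediate
25 | (5S)-3-{[(tert-butyldimethylsilyl)oxy]methyl}-5-[(2E)-3-iodo-2-methylprop-2-en-1-yl]furan-2(5H)-one | O=C1O[C@@H](C/C(C)=C/I)C=C1CO[Si](C)(C)C(C)(C)C | intermediate
26 | [(3E)-5,5-dimethoxy-3-{[(tert-butyldiphenylsilyl)oxy]methyl}pent-3-en-1-yl]zinc iodide | COC(OC)/C=C(\CC[Zn]I)CO[Si](c1ccccc1)(c1ccccc1)C(C)(C)C | intermediate (not isolated)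
27 | (5S)-3-{[(tert-butyldimethylsilyl)oxy]methyl}-5-[(2E,6E)-8,8-dimethoxy-2-methyl-6-{[(tert-butyldiphenylsilyl)oxy]methyl}octa-2,6-dien-1-yl]furan-2(5H)-one | COC(OC)/C=C(CO[Si](c1ccccc1)(c1ccccc1)C(C)(C)C)\CC/C=C(C)/C[C@@H]1OC(=O)C(CO[Si](C)(C)C(C)(C)C)=C1 | intermediate
28 | (2E,6E)-8-[(2S)-4-(hydroxymethyl)-5-oxo-2,5-dihydrofuran-2-yl]-7-methyl-3-{[(tert-butyldiphenylsilyl)oxy]methyl}octa-2,6-dienal | O=C/C=C(CO[Si](c1ccccc1)(c1ccccc1)C(C)(C)C)\CC/C=C(C)/C[C@@H]1OC(=O)C(CO)=C1 | intermediate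
29 | methanesulfonate of 28 (C13–OMs) | O=C/C=C(CO[Si](c1ccccc1)(c1ccccc1)C(C)(C)C)\CC/C=C(C)/C[C@@H]1OC(=O)C(COS(C)(=O)=O)=C1 | intermediate (not isolated)
30 | (2E,6E)-8-[(2S)-4-(bromomethyl)-5-oxo-2,5-dihydrofuran-2-yl]-7-methyl-3-{[(tert-butyldiphenylsilyl)oxy]methyl}octa-2,6-dienal | O=C/C=C(CO[Si](c1ccccc1)(c1ccccc1)C(C)(C)C)\CC/C=C(C)/C[C@@H]1OC(=O)C(CBr)=C1 | intermediate
31 | (6R,7S,8S)-15-[(tert-butyldiphenylsilyl)oxy]-6-hydroxygermacra-1(10)E,4E,11(13)-trien-12,8-olide | C=C1C(=O)O[C@H]2C/C(C)=C/CC/C(CO[Si](c3ccccc3)(c3ccccc3)C(C)(C)C)=C\[C@@H](O)[C@H]12 | intermediate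
32 | (6R,7S,8S)-6,15-dihydroxygermacra-1(10)E,4E,11(13)-trien-12,8-olide | C=C1C(=O)O[C@H]2C/C(C)=C/CC/C(CO)=C\[C@@H](O)[C@H]12 | intermediate
33 | (6R,7S,8S)-15-acetoxy-6-hydroxygermacra-1(10)E,4E,11(13)-trien-12,8-olide | C=C1C(=O)O[C@H]2C/C(C)=C/CC/C(COC(C)=O)=C\[C@@H](O)[C@H]12 | intermediate
34 | 2-methylprop-2-en-1-ol | C=C(C)CO | starting material
35 | [(2S)-2-methyloxiran-2-yl]methanol | OC[C@]1(C)OC1 | intermediate
36 | (2R)-2-methyloxirane-2-carboxylic acid | OC(=O)[C@]1(C)OC1 | intermediate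
37 | (2R)-2,3-dihydroxy-2-methylpropanoic acid | OC(=O)[C@](C)(O)CO | intermediate
38 | triethylsilyl (2R)-2-methyl-2,3-bis[(triethylsilyl)oxy]propanoate | CC[Si](CC)(CC)OC(=O)[C@](C)(O[Si](CC)(CC)CC)CO[Si](CC)(CC)CC | intermediate (not isolated)
39 | (2R)-2-methyl-2,3-bis[(triethylsilyl)oxy]propanoic acid | OC(=O)[C@](C)(O[Si](CC)(CC)CC)CO[Si](CC)(CC)CC | intermediate
40 | (2R)-2-methyl-2,3-bis[(triethylsilyl)oxy]propanoic 2,4,6-trichlorobenzoic anhydride | O=C(OC(=O)[C@](C)(O[Si](CC)(CC)CC)CO[Si](CC)(CC)CC)c1c(Cl)cc(Cl)cc1Cl | intermediate (not isolated)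
41 | (6R,7R,8S)-15-acetoxy-6-{[(2R)-2-methyl-2,3-bis(triethylsilyloxy)propanoyl]oxy}germacra-1(10)E,4E,11(13)-trien-12,8-olide | C=C1C(=O)O[C@H]2C/C(C)=C/CC/C(COC(C)=O)=C\[C@@H](OC(=O)[C@](C)(O[Si](CC)(CC)CC)CO[Si](CC)(CC)CC)[C@H]12 | intermediate
42 | (6R,7R,8S)-15-acetoxy-6-{[(2R)-2,3-dihydroxy-2-methylpropanoyl]oxy}germacra-1(10)E,4E,11(13)-trien-12,8-olide | C=C1C(=O)O[C@H]2C/C(C)=C/CC/C(COC(C)=O)=C\[C@@H](OC(=O)[C@](C)(O)CO)[C@H]12 | target

**Step count and risks**

Total step count: 27. Longest linear sequence: 15 steps (steps 1–7, 16–21, 26 and 27).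

Most likely to fail, step 19 (CrCl2 macrocyclisation). The strained ring may give oligomers, or the tether may override the acyclic stereochemical model at C6/C7. The fallback sets out from 25 and 11 and comes back at 31: the C6–C7 bond is made first between two open fragments, and the ring is closed afterwards at C1–C2. Desilylation of 25 (AcOH/THF/H2O) gives (5S)-3-(hydroxymethyl)-5-[(2E)-3-iodo-2-methylprop-2-en-1-yl]furan-2(5H)-one F1, and CBr4/PPh3 converts it to (5S)-3-(bromomethyl)-5-[(2E)-3-iodo-2-methylprop-2-en-1-yl]furan-2(5H)-one F2. Hydrolysis of acetal 11 (PPTS, acetone/H2O) gives (2E)-5-iodo-3-{[(tert-butyldiphenylsilyl)oxy]methyl}pent-2-enal F3. Indium-mediated Barbier allylation of F3 by F2 (In powder, THF/H2O) gives (3-methylidene, 4S,5S)-4-[(1R,2E)-1-hydroxy-5-iodo-3-{[(tert-butyldiphenylsilyl)oxy]methyl}pent-2-en-1-yl]-5-[(2E)-3-iodo-2-methylprop-2-en-1-yl]-3-methylideneoxolan-2-one F4, with the same anti/trans sense. Zn dust/LiCl inserts only into the primary C–I bond of F4 to give the corresponding alkylzinc iodide F5, and slow addition of F5 to Pd2(dba)3/SPhos at high dilution (intramolecular Negishi coupling with the vinyl iodide) closes the ring to 31.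

Second, step 6 (mono-hydroboration of the conjugated diene). Over-hydroboration or attack at the internal alkene would erode the yield. The fallback sets out from 4, 18 and 23 and comes back at 27: the sp3–sp2 disconnection is moved from C1–C2 to C3–C4, so no diene is needed. MnO2 oxidation of 4 gives (2Z)-4-[(tert-butyldiphenylsilyl)oxy]-3-iodobut-2-enal F6, and HC(OMe)3/PPTS gives tert-butyl{[(2Z)-2-iodo-4,4-dimethoxybut-2-en-1-yl]oxy}diphenylsilane F7. On the other side, vinylalane 19 (made from 18 as in step 11) is activated with n-BuLi and quenched with oxirane instead of iodine to give (3S,5E)-5-methylocta-1,5-diene-3,8-diol F8. Selective iodination of the primary alcohol (PPh3, imidazole, I2, −20 °C) gives (3S,5E)-8-iodo-5-methylocta-1,5-dien-3-ol F9, and carbodiimide esterification with 23 gives (3S,5E)-8-iodo-5-methylocta-1,5-dien-3-yl 2-{[(tert-butyldimethylsilyl)oxy]methyl}prop-2-enoate F10. Ring-closing metathesis gives (5S)-3-{[(tert-butyldimethylsilyl)oxy]methyl}-5-[(2E)-5-iodo-2-methylpent-2-en-1-yl]furan-2(5H)-one F11. Zinc insertion gives the alkylzinc iodide {(3E)-5-[(2S)-4-{[(tert-butyldimethylsilyl)oxy]methyl}-5-oxo-2,5-dihydrofuran-2-yl]-4-methylpent-3-en-1-yl}zinc iodide F12, and PdCl2(dppf)-catalysed Negishi coupling of F12 with F7 gives 27.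

Third, step 26 (acylation of the hindered C6 alcohol by an acid whose α-carbon is fully substituted and carries two bulky silyl ethers). The fallback sets out from 37 (and 33) and comes back at 42: the acyl donor is redesigned, with the tertiary hydroxyl left free so the donor is far less hindered. Treatment of 37 with TBSCl/imidazole gives tert-butyldimethylsilyl (2R)-3-[(tert-butyldimethylsilyl)oxy]-2-hydroxy-2-methylpropanoate F13 (not isolated), and K2CO3/MeOH cleaves its silyl ester to (2R)-3-[(tert-butyldimethylsilyl)oxy]-2-hydroxy-2-methylpropanoic acid F14. Carbodiimide/DMAP coupling of F14 with 33 (the tertiary hydroxyl does not compete) gives (6R,7R,8S)-15-acetoxy-6-{[(2R)-3-(tert-butyldimethylsilyloxy)-2-hydroxy-2-methylpropanoyl]oxy}germacra-1(10)E,4E,11(13)-trien-12,8-olide F15, and HF·pyridine then gives 42.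

**Further compounds**

F1 | step 19 | (5S)-3-(hydroxymethyl)-5-[(2E)-3-iodo-2-methylprop-2-en-1-yl]furan-2(5H)-one | O=C1O[C@@H](C/C(C)=C/I)C=C1CO
F2 | step 19 | (5S)-3-(bromomethyl)-5-[(2E)-3-iodo-2-methylprop-2-en-1-yl]furan-2(5H)-one | O=C1O[C@@H](C/C(C)=C/I)C=C1CBr
F3 | step 19 | (2E)-5-iodo-3-{[(tert-butyldiphenylsilyl)oxy]methyl}pent-2-enal | O=C/C=C(\CCI)CO[Si](c1ccccc1)(c1ccccc1)C(C)(C)C
F4 | step 19 | (4S,5S)-4-[(1R,2E)-1-hydroxy-5-iodo-3-{[(tert-butyldiphenylsilyl)oxy]methyl}pent-2-en-1-yl]-5-[(2E)-3-iodo-2-methylprop-2-en-1-yl]-3-methylideneoxolan-2-one | C=C1C(=O)O[C@@H](C/C(C)=C/I)[C@@H]1[C@H](O)/C=C(\CCI)CO[Si](c1ccccc1)(c1ccccc1)C(C)(C)C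
F5 | step 19 | alkylzinc iodide of F4 (zinc on the primary carbon C2) | C=C1C(=O)O[C@@H](C/C(C)=C/I)[C@@H]1[C@H](O)/C=C(\CC[Zn]I)CO[Si](c1ccccc1)(c1ccccc1)C(C)(C)C
F6 | step 6 | (2Z)-4-[(tert-butyldiphenylsilyl)oxy]-3-iodobut-2-enal | O=C/C=C(\I)CO[Si](c1ccccc1)(c1ccccc1)C(C)(C)C
F7 | step 6 | tert-butyl{[(2Z)-2-iodo-4,4-dimethoxybut-2-en-1-yl]oxy}diphenylsilane | COC(OC)/C=C(\I)CO[Si](c1ccccc1)(c1ccccc1)C(C)(C)C
F8 | step 6 | (3S,5E)-5-methylocta-1,5-diene-3,8-diol | C=C[C@@H](O)C/C(C)=C/CCO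
F9 | step 6 | (3S,5E)-8-iodo-5-methylocta-1,5-dien-3-ol | C=C[C@@H](O)C/C(C)=C/CCI
F10 | step 6 | (3S,5E)-8-iodo-5-methylocta-1,5-dien-3-yl 2-{[(tert-butyldimethylsilyl)oxy]methyl}prop-2-enoate | C=C[C@@H](OC(=O)C(=C)CO[Si](C)(C)C(C)(C)C)C/C(C)=C/CCI
F11 | step 6 | (5S)-3-{[(tert-butyldimethylsilyl)oxy]methyl}-5-[(2E)-5-iodo-2-methylpent-2-en-1-yl]furan-2(5H)-one | O=C1O[C@@H](C/C(C)=C/CCI)C=C1CO[Si](C)(C)C(C)(C)C
F12 | step 6 | {(3E)-5-[(2S)-4-{[(tert-butyldimethylsilyl)oxy]methyl}-5-oxo-2,5-dihydrofuran-2-yl]-4-methylpent-3-en-1-yl}zinc iodide | O=C1O[C@@H](C/C(C)=C/CC[Zn]I)C=C1CO[Si](C)(C)C(C)(C)C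
F13 | step 26 | tert-butyldimethylsilyl (2R)-3-[(tert-butyldimethylsilyl)oxy]-2-hydroxy-2-methylpropanoate | CC(C)(C)[Si](C)(C)OC(=O)[C@](C)(O)CO[Si](C)(C)C(C)(C)C
F14 | step 26 | (2R)-3-[(tert-butyldimethylsilyl)oxy]-2-hydroxy-2-methylpropanoic acid | OC(=O)[C@](C)(O)CO[Si](C)(C)C(C)(C)C
F15 | step 26 | (6R,7R,8S)-15-acetoxy-6-{[(2R)-3-(tert-butyldimethylsilyloxy)-2-hydroxy-2-methylpropanoyl]oxy}germacra-1(10)E,4E,11(13)-trien-12,8-olide | C=C1C(=O)O[C@H]2C/C(C)=C/CC/C(COC(C)=O)=C\[C@@H](OC(=O)[C@](C)(O)CO[Si](C)(C)C(C)(C)C)[C@H]12
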